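**Plan**
- Retrosynthetic cuts, in order: the O–S bond of the sulfate; the C7a–O1 aryl ether bond of the dihydrofuran; the C2–C3 bond (aldol); the C3a–CH2 bond on ring B (Claisen), leading back to eugenol.
- Enabling feature: O1 joins the benzylic carbinol carbon C2 (bearing guaiacyl ring A) to C7a of ring B. C7a is the phenolic carbon of eugenol and can carry a triflate, and with C3 holding ring B and the CH2OH the open form is a 2-aryl-1,3-diol whose secondary oxygen can reach C7a.
- Forward: the ring-B arylacetic acid is built from eugenol, an Evans syn-aldol attaches ring A, reduction and primary silylation give the coupling precursor, the palladium C–O coupling closes the only new ring, and chain desilylation, sulfation and two deprotections finish.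
- Stereochemistry: both centres come from the boron aldol under control of an (S)-4-benzyloxazolidinone, giving the (2S,3S) adduct, which is the (1S,2R) diol. The coupling breaks no bond at either centre, so they become (2S,3R) in the target.

Key step: step 12

Abbreviations: TBS = tert-butyldimethylsilyl, TBDPS = tert-butyldiphenylsilyl, Tf = trifluoromethanesulfonyl, Bn = benzyl. "ArB" is the ring-B group 5-[3-(TBS-oxy)propyl]-3-methoxy-2-(TfO)phenyl. Positions O1, C2, C3, C3a, C4–C7, C7a are those of 2,3-dihydrobenzofuran.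

Assumption: the target is drawn as the free hydrogen sulfate, so the sulfate half-esters 23–25 are formulated as free acids. In practice they would be handled as pyridinium or tetrabutylammonium salts, and the acid form would be released only in the last work-up by brief cation exchange in the cold.

**Step 1**
Reactants: 1 eugenol
Product: 3 4-(3-hydroxypropyl)-2-methoxyphenol (dihydroconiferyl alcohol), via B-alkyl-9-BBN adduct 2 (not isolated)
Conditions: 9-BBN (2.2 equiv), THF, 0 °C to rt; then aq NaOH, 30% H2O2, 0 °C to rt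
Reagents that add atoms: hydrogen peroxide, OO
Why: Hydroboration–oxidation with the bulky borane should place boron at the terminal carbon of the allyl group and give the primary alcohol, the phenol at most consuming extra borane as a borinate that is hydrolysed on work-up.

**Step 2**
Reactants: 3 dihydroconiferyl alcohol; 4 allyl bromide
Product: 5 3-[4-(allyloxy)-3-methoxyphenyl]propan-1-ol
Conditions: K2CO3, acetone, reflux
Reagents that add atoms: none
Why: In this Williamson ether synthesis K2CO3 deprotonates only the phenol, so the phenoxide should be allylated while the aliphatic hydroxyl stays free.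

**Step 3**
Reactants: 5 3-[4-(allyloxy)-3-methoxyphenyl]propan-1-ol
Product: 6 {3-[4-(allyloxy)-3-methoxyphenyl]propoxy}(tert-butyl)dimethylsilane
Conditions: TBSCl, imidazole, CH2Cl2, rt
Reagents that add atoms: tert-butyldimethylsilyl chloride, CC(C)(C)[Si](C)(C)Cl
Why: Imidazole-promoted silylation of the only hydroxyl should give a silyl ether that tolerates the heat, base, borohydride and palladium steps ahead and can later be removed in the presence of TBDPS.

**Step 4**
Reactants: 6 {3-[4-(allyloxy)-3-methoxyphenyl]propoxy}(tert-butyl)dimethylsilane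
Product: 7 2-allyl-4-[3-(TBS-oxy)propyl]-6-methoxyphenol
Conditions: N,N-diethylaniline, 195 °C, sealed vessel
Reagents that add atoms: none
Why: The aromatic Claisen rearrangement can deliver the allyl group only to the single free ortho carbon (the other ortho position carries OMe and the para position the chain), and tautomerisation then restores the phenol.

**Step 5**
Reactants: 7 2-allyl-4-[3-(TBS-oxy)propyl]-6-methoxyphenol
Product: 8 2-allyl-4-[3-(TBS-oxy)propyl]-6-methoxyphenyl trifluoromethanesulfonate
Conditions: Tf2O, pyridine, CH2Cl2, 0 °C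
Reagents that add atoms: trifluoromethanesulfonic anhydride, O=S(=O)(OS(=O)(=O)C(F)(F)F)C(F)(F)F
Why: O-Sulfonylation of the phenol installs at the future C7a the leaving group for the later coupling, and as a triflate this oxygen is also masked through the oxidation and aldol steps.

**Step 6**
Reactants: 8 2-allyl-4-[3-(TBS-oxy)propyl]-6-methoxyphenyl trifluoromethanesulfonate
Product: 10 2-ArB-acetaldehyde, via 1,2-diol 9 (not isolated)
Conditions: OsO4 (2 mol %), NaIO4 (4 equiv), 2,6-lutidine, 1,4-dioxane/H2O, rt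
Reagents that add atoms: osmium tetroxide, O=[Os](=O)(=O)=O (oxygen donor, regenerated by sodium periodate, [Na+].[O-]I(=O)(=O)=O)
Why: Lemieux–Johnson cleavage (dihydroxylation, then periodate glycol cleavage) should shorten the allyl group by one carbon to the arylacetaldehyde without touching the triflate, the silyl ether or the arene.

**Step 7**
Reactants: 10 2-ArB-acetaldehyde
Product: 11 2-ArB-acetic acid
Conditions: NaClO2, NaH2PO4, 2-methyl-2-butene, t-BuOH/H2O, rt
Reagents that add atoms: sodium chlorite, [Na+].[O-]Cl=O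
Why: Pinnick oxidation converts the sensitive crude aldehyde into the acid under buffered conditions, with the alkene scavenger removing hypochlorous acid before it can chlorinate ring B.

**Step 8**
Reactants: 11 2-ArB-acetic acid; 12 (S)-4-benzyloxazolidin-2-one
Product: 14 (S)-4-benzyl-3-(2-ArB-acetyl)oxazolidin-2-one, via mixed pivalic anhydride 13 (not isolated)
Conditions: t-BuCOCl, Et3N, THF, −20 °C; then 12, LiCl, −20 °C to rt
Reagents that add atoms: none
Why: N-Acylation through the mixed pivalic anhydride should occur at the unhindered arylacetyl carbonyl under LiCl activation, avoiding both an acid chloride and a strongly basic lithiated auxiliary next to the triflate.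

**Step 9**
Reactants: 14 (S)-4-benzyl-3-(2-ArB-acetyl)oxazolidin-2-one; 15 4-(benzyloxy)-3-methoxybenzaldehyde
Product: 18 (S)-4-benzyl-3-[(2S,3S)-2-ArB-3-[4-(benzyloxy)-3-methoxyphenyl]-3-hydroxypropanoyl]oxazolidin-2-one, via Z-boron enolate 16 (not isolated), via boron aldolate 17 (not isolated)
Conditions: Bu2BOTf, i-Pr2NEt, CH2Cl2, −78 to 0 °C; then 15, −78 to 0 °C; then pH 7 phosphate buffer, MeOH, 30% H2O2, 0 °C
Reagents that add atoms: none
Why: In this Evans syn-aldol the Z-dibutylboron enolate reacts through a closed Zimmerman–Traxler chair in which the auxiliary benzyl group blocks one enolate face, which should set both stereocentres as the (2S,3S) syn adduct and form the C2–C3 bond of the target.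

**Step 10**
Reactants: 18 the (2S,3S) aldol adduct
Product: 19 (1S,2R)-1-[4-(benzyloxy)-3-methoxyphenyl]-2-ArB-propane-1,3-diol
Conditions: LiBH4, MeOH (1.5 equiv), THF, 0 °C
Reagents that add atoms: none
Why: Reductive cleavage of the N-acyloxazolidinone by LiBH4 at the exocyclic carbonyl should release the auxiliary and give the primary alcohol, taking the ester oxidation level out before the basic coupling so that no retro-aldol path remains there; the aryl triflate is inert to borohydride.

**Step 11**
Reactants: 19 (1S,2R)-1-[4-(benzyloxy)-3-methoxyphenyl]-2-ArB-propane-1,3-diol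
Product: 20 (1S,2R)-1-[4-(benzyloxy)-3-methoxyphenyl]-2-ArB-3-(TBDPS-oxy)propan-1-ol
Conditions: TBDPSCl, imidazole, CH2Cl2, 0 °C
Reagents that add atoms: tert-butyldiphenylsilyl chloride, CC(C)(C)[Si](Cl)(c1ccccc1)c1ccccc1
Why: The bulky chlorosilane should silylate the primary hydroxyl selectively and leave the hindered secondary benzylic hydroxyl free as the only oxygen nucleophile for ring closure.

**Step 12**
Reactants: 20 (1S,2R)-1-[4-(benzyloxy)-3-methoxyphenyl]-2-ArB-3-(TBDPS-oxy)propan-1-ol
Product: 21 (2S,3R)-2-[4-(benzyloxy)-3-methoxyphenyl]-3-[(TBDPS-oxy)methyl]-5-[3-(TBS-oxy)propyl]-7-methoxy-2,3-dihydrobenzofuran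
Conditions: Pd(OAc)2 (5 mol %), racemic 2-(di-tert-butylphosphino)-1,1'-binaphthyl (7 mol %), Cs2CO3 (1.5 equiv), toluene, 70–80 °C
Reagents that add atoms: none
Why: Pd(OAc)2 is reduced in situ to a zerovalent palladium–phosphine complex that inserts into the C7a–OTf bond of ring B; Cs2CO3 then brings the C1 carbinol onto the arylpalladium triflate (divalent palladium) as an alkoxide, and C–O reductive elimination from the six-membered aryl(alkoxo)palladacycle forms C7a–O1. The closest known reaction type is the Buchwald–Hartwig-type intramolecular etherification of aryl halides and sulfonates with secondary alcohols using Pd(OAc)2, a di-tert-butyl(biaryl)phosphine and Cs2CO3. The dihydrofuran ring closes in a 5-exo sense, the oxygen being delivered to the arene carbon that carried the triflate. No stereocentre is created: the carbinol C–O bond and the C3–H bond are never broken, so C2 is retained and the trans (2S,3R) arrangement set in the aldol step is carried over unchanged. The step needs reductive elimination to outrun β-hydride elimination of the benzylic alkoxide and base-induced loss or transfer of the triflyl group; the bulky electron-rich phosphine speeds reductive elimination at the doubly ortho-substituted carbon, the sparingly soluble carbonate keeps the free alkoxide concentration low, and the silyl cap on the primary hydroxyl leaves the secondary oxygen as the only nucleophile.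

**Step 13**
Reactants: 21 the bis-silylated dihydrobenzofuran
Product: 22 3-[(2S,3R)-2-[4-(benzyloxy)-3-methoxyphenyl]-3-[(TBDPS-oxy)methyl]-7-methoxy-2,3-dihydrobenzofuran-5-yl]propan-1-ol
Conditions: pyridinium p-toluenesulfonate (0.2 equiv), MeOH, rt
Reagents that add atoms: none
Why: Acid-catalysed methanolysis should remove the primary TBS ether while the far more acid-stable TBDPS ether and the benzylic ring ether survive this weak acid.

**Step 14**
Reactants: 22 the chain alcohol
Product: 23 3-[(2S,3R)-2-[4-(benzyloxy)-3-methoxyphenyl]-3-[(TBDPS-oxy)methyl]-7-methoxy-2,3-dihydrobenzofuran-5-yl]propyl hydrogen sulfate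
Conditions: SO3·pyridine (3 equiv), pyridine, rt
Reagents that add atoms: sulfur trioxide–pyridine complex, [O-]S(=O)(=O)[n+]1ccccc1
Why: O-Sulfation by the SO3·pyridine complex can occur only at the single free hydroxyl, since the phenol and the other primary alcohol are both protected.

**Step 15**
Reactants: 23 the silylated sulfate
Product: 24 3-[(2S,3R)-2-[4-(benzyloxy)-3-methoxyphenyl]-3-(hydroxymethyl)-7-methoxy-2,3-dihydrobenzofuran-5-yl]propyl hydrogen sulfate
Conditions: Bu4NF, THF, rt
Reagents that add atoms: none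
Why: Fluoride-mediated desilylation frees the C3 hydroxymethyl group, and the sulfate monoester, present as its anion, is inert to fluoride and mild base.

**Step 16**
Reactants: 24 the O-benzyl sulfate
Product: 25 3-[(2S,3R)-2-(4-hydroxy-3-methoxyphenyl)-3-(hydroxymethyl)-7-methoxy-2,3-dihydrobenzofuran-5-yl]propyl hydrogen sulfate (target)
Conditions: H2 (1 atm), Pd/C (10% palladium on carbon), MeOH, rt; filtration; then cation-exchange resin (H+ form), MeOH/H2O, 0 °C
Reagents that add atoms: none
Why: Catalytic hydrogenolysis under neutral conditions should cleave the O-benzyl ether faster than the ring C2–O bond and leave the sulfate salt untouched, after which cold ion exchange gives the hydrogen sulfate as drawn.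

**Compound list**
1 | eugenol (4-allyl-2-methoxyphenol) | C=CCc1ccc(O)c(OC)c1 | starting material
2 | B-[3-(4-hydroxy-3-methoxyphenyl)propyl]-9-borabicyclo[3.3.1]nonane (formed in situ) | COc1cc(CCCB2C3CCCC2CCC3)ccc1O | intermediate
3 | 4-(3-hydroxypropyl)-2-methoxyphenol | COc1cc(CCCO)ccc1O | intermediate
4 | allyl bromide | C=CCBr | starting material
5 | 3-[4-(allyloxy)-3-methoxyphenyl]propan-1-ol | COc1cc(CCCO)ccc1OCC=C | intermediate
6 | {3-[4-(allyloxy)-3-methoxyphenyl]propoxy}(tert-butyl)dimethylsilane | COc1cc(CCCO[Si](C)(C)C(C)(C)C)ccc1OCC=C | intermediate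
7 | 2-allyl-4-[3-(TBS-oxy)propyl]-6-methoxyphenol | COc1cc(CCCO[Si](C)(C)C(C)(C)C)cc(CC=C)c1O | intermediate
8 | 2-allyl-4-[3-(TBS-oxy)propyl]-6-methoxyphenyl trifluoromethanesulfonate | COc1cc(CCCO[Si](C)(C)C(C)(C)C)cc(CC=C)c1OS(=O)(=O)C(F)(F)F | intermediate
9 | 3-ArB-propane-1,2-diol, racemic (formed in situ) | COc1cc(CCCO[Si](C)(C)C(C)(C)C)cc(CC(O)CO)c1OS(=O)(=O)C(F)(F)F | intermediate
10 | 2-ArB-acetaldehyde | COc1cc(CCCO[Si](C)(C)C(C)(C)C)cc(CC=O)c1OS(=O)(=O)C(F)(F)F | intermediate
11 | 2-ArB-acetic acid | COc1cc(CCCO[Si](C)(C)C(C)(C)C)cc(CC(=O)O)c1OS(=O)(=O)C(F)(F)F | intermediate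
12 | (S)-4-benzyloxazolidin-2-one | O=C1N[C@@H](Cc2ccccc2)CO1 | starting material
13 | 2-ArB-acetic pivalic anhydride (formed in situ) | COc1cc(CCCO[Si](C)(C)C(C)(C)C)cc(CC(=O)OC(=O)C(C)(C)C)c1OS(=O)(=O)C(F)(F)F | intermediate
14 | (S)-4-benzyl-3-(2-ArB-acetyl)oxazolidin-2-one | COc1cc(CCCO[Si](C)(C)C(C)(C)C)cc(CC(=O)N2[C@@H](Cc3ccccc3)COC2=O)c1OS(=O)(=O)C(F)(F)F | intermediate
15 | 4-(benzyloxy)-3-methoxybenzaldehyde (O-benzylvanillin) | COc1cc(C=O)ccc1OCc1ccccc1 | starting material
16 | Z-dibutylboron enolate of 14 (formed in situ) | CCCCB(CCCC)O/C(=C\c1cc(CCCO[Si](C)(C)C(C)(C)C)cc(OC)c1OS(=O)(=O)C(F)(F)F)N1[C@@H](Cc2ccccc2)COC1=O | intermediate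
17 | O-dibutylboryl aldolate of 18 (formed in situ) | COc1cc([C@@H](OB(CCCC)CCCC)[C@@H](C(=O)N2[C@@H](Cc3ccccc3)COC2=O)c4cc(CCCO[Si](C)(C)C(C)(C)C)cc(OC)c4OS(=O)(=O)C(F)(F)F)ccc1OCc5ccccc5 | intermediate
18 | (S)-4-benzyl-3-[(2S,3S)-2-ArB-3-[4-(benzyloxy)-3-methoxyphenyl]-3-hydroxypropanoyl]oxazolidin-2-one | COc1cc([C@@H](O)[C@@H](C(=O)N2[C@@H](Cc3ccccc3)COC2=O)c4cc(CCCO[Si](C)(C)C(C)(C)C)cc(OC)c4OS(=O)(=O)C(F)(F)F)ccc1OCc5ccccc5 | intermediate
19 | (1S,2R)-1-[4-(benzyloxy)-3-methoxyphenyl]-2-ArB-propane-1,3-diol | COc1cc([C@@H](O)[C@@H](CO)c2cc(CCCO[Si](C)(C)C(C)(C)C)cc(OC)c2OS(=O)(=O)C(F)(F)F)ccc1OCc3ccccc3 | intermediate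
20 | (1S,2R)-1-[4-(benzyloxy)-3-methoxyphenyl]-2-ArB-3-(TBDPS-oxy)propan-1-ol | COc1cc([C@@H](O)[C@@H](CO[Si](c2ccccc2)(c3ccccc3)C(C)(C)C)c4cc(CCCO[Si](C)(C)C(C)(C)C)cc(OC)c4OS(=O)(=O)C(F)(F)F)ccc1OCc5ccccc5 | intermediate
21 | (2S,3R)-2-[4-(benzyloxy)-3-methoxyphenyl]-3-[(TBDPS-oxy)methyl]-5-[3-(TBS-oxy)propyl]-7-methoxy-2,3-dihydrobenzofuran | COc1cc([C@H]2Oc3c(OC)cc(CCCO[Si](C)(C)C(C)(C)C)cc3[C@@H]2CO[Si](c4ccccc4)(c5ccccc5)C(C)(C)C)ccc1OCc6ccccc6 | intermediate
22 | 3-[(2S,3R)-2-[4-(benzyloxy)-3-methoxyphenyl]-3-[(TBDPS-oxy)methyl]-7-methoxy-2,3-dihydrobenzofuran-5-yl]propan-1-ol | COc1cc([C@H]2Oc3c(OC)cc(CCCO)cc3[C@@H]2CO[Si](c4ccccc4)(c5ccccc5)C(C)(C)C)ccc1OCc6ccccc6 | intermediate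
23 | 3-[(2S,3R)-2-[4-(benzyloxy)-3-methoxyphenyl]-3-[(TBDPS-oxy)methyl]-7-methoxy-2,3-dihydrobenzofuran-5-yl]propyl hydrogen sulfate | COc1cc([C@H]2Oc3c(OC)cc(CCCOS(=O)(=O)O)cc3[C@@H]2CO[Si](c4ccccc4)(c5ccccc5)C(C)(C)C)ccc1OCc6ccccc6 | intermediate
24 | 3-[(2S,3R)-2-[4-(benzyloxy)-3-methoxyphenyl]-3-(hydroxymethyl)-7-methoxy-2,3-dihydrobenzofuran-5-yl]propyl hydrogen sulfate | COc1cc([C@H]2Oc3c(OC)cc(CCCOS(=O)(=O)O)cc3[C@@H]2CO)ccc1OCc4ccccc4 | intermediate
25 | 3-[(2S,3R)-2-(4-hydroxy-3-methoxyphenyl)-3-(hydroxymethyl)-7-methoxy-2,3-dihydrobenzofuran-5-yl]propyl hydrogen sulfate | COc1cc([C@H]2Oc3c(OC)cc(CCCOS(=O)(=O)O)cc3[C@@H]2CO)ccc1O | target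

**Step count**
Total step count: 16. Longest linear sequence: 16 steps, from eugenol; the auxiliary 12 and the aldehyde 15 are bought.

**Steps most likely to fail**

1. Step 12. β-Hydride elimination from the benzylic palladium alkoxide, base-induced cleavage or transfer of the triflyl group, or migration of the TBDPS group onto the secondary oxygen could outpace C–O reductive elimination at the crowded C7a. The fallback sets out from 20 and forms the other ring C–O bond. Tetraethylammonium hydroxide in dioxane should cleave the triflate to (1S,2R)-1-[4-(benzyloxy)-3-methoxyphenyl]-2-{2-hydroxy-3-methoxy-5-[3-(TBS-oxy)propyl]phenyl}-3-(TBDPS-oxy)propan-1-ol F1. BF3·OEt2 in CH2Cl2 at low temperature would then ionise the p-benzyloxybenzylic alcohol, and the phenol oxygen should trap the cation on the face opposite the C3 substituent. This cyclodehydration forms C2–O1, with C3 directing C2 to the trans isomer, and the route is rejoined at 21.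

2. Step 9. The stabilised arylacetyl enolate may add slowly to the electron-rich aldehyde, and retro-aldol equilibration or epimerisation at the acidic α-aryl carbon could erode the syn selectivity. The fallback sets out from 11 and sets the centres by reduction. Trimethylsilyldiazomethane should give methyl 2-ArB-acetate F2. Its lithium enolate (LDA, THF, −78 °C) would add to 15 to give methyl 2-ArB-3-[4-(benzyloxy)-3-methoxyphenyl]-3-hydroxypropanoate F3 as a diastereomer mixture. Dess–Martin periodinane would oxidise this to the configurationally labile methyl 2-ArB-3-[4-(benzyloxy)-3-methoxyphenyl]-3-oxopropanoate F4. Noyori transfer hydrogenation with RuCl(p-cymene)[(S,S)-TsDPEN] in HCO2H/Et3N, run as a dynamic kinetic resolution, should then give methyl (2S,3S)-2-ArB-3-[4-(benzyloxy)-3-methoxyphenyl]-3-hydroxypropanoate F5. Reduction with LiBH4 rejoins the route at 19.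

3. Step 10. The lithium aldolate may fragment by retro-aldol, or hydride may attack the ring carbonyl of the hindered imide and open the auxiliary. The fallback sets out from 18 and separates cleavage from reduction. LiOH/H2O2 in THF/H2O at 0 °C should hydrolyse the imide selectively at the exocyclic carbonyl to (2S,3S)-2-ArB-3-[4-(benzyloxy)-3-methoxyphenyl]-3-hydroxypropanoic acid F6. BH3·SMe2 in THF would then reduce the carboxylic acid in the presence of the triflate and silyl ether, rejoining the route at 19.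

**Further compounds**
F1 | step 12 | (1S,2R)-1-[4-(benzyloxy)-3-methoxyphenyl]-2-{2-hydroxy-3-methoxy-5-[3-(TBS-oxy)propyl]phenyl}-3-(TBDPS-oxy)propan-1-ol | COc1cc([C@@H](O)[C@@H](CO[Si](c2ccccc2)(c3ccccc3)C(C)(C)C)c4cc(CCCO[Si](C)(C)C(C)(C)C)cc(OC)c4O)ccc1OCc5ccccc5
F2 | step 9 | methyl 2-ArB-acetate | COC(=O)Cc1cc(CCCO[Si](C)(C)C(C)(C)C)cc(OC)c1OS(=O)(=O)C(F)(F)F
F3 | step 9 | methyl 2-ArB-3-[4-(benzyloxy)-3-methoxyphenyl]-3-hydroxypropanoate (diastereomer mixture) | COC(=O)C(c1cc(CCCO[Si](C)(C)C(C)(C)C)cc(OC)c1OS(=O)(=O)C(F)(F)F)C(O)c2ccc(OCc3ccccc3)c(OC)c2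
F4 | step 9 | methyl 2-ArB-3-[4-(benzyloxy)-3-methoxyphenyl]-3-oxopropanoate (racemic) | COC(=O)C(c1cc(CCCO[Si](C)(C)C(C)(C)C)cc(OC)c1OS(=O)(=O)C(F)(F)F)C(=O)c2ccc(OCc3ccccc3)c(OC)c2
F5 | step 9 | methyl (2S,3S)-2-ArB-3-[4-(benzyloxy)-3-methoxyphenyl]-3-hydroxypropanoate | COc1cc([C@@H](O)[C@@H](C(=O)OC)c2cc(CCCO[Si](C)(C)C(C)(C)C)cc(OC)c2OS(=O)(=O)C(F)(F)F)ccc1OCc3ccccc3
F6 | step 10 | (2S,3S)-2-ArB-3-[4-(benzyloxy)-3-methoxyphenyl]-3-hydroxypropanoic acid | COc1cc([C@@H](O)[C@@H](C(=O)O)c2cc(CCCO[Si](C)(C)C(C)(C)C)cc(OC)c2OS(=O)(=O)C(F)(F)F)ccc1OCc3ccccc3
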